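**Retrosynthetic overview**

1. Target 22 is (2S)-5,7-dihydroxy-6-[(2R)-1-methylpiperidin-2-yl]flavanone: ring A (phloroglucinol ring), ring B (phenyl), ring C (pyranone) and the piperidine ring D (N1', C2'–C6') on C6.
2. Feature used: in ring D, C3', C4', C5' and C6' are unsubstituted CH2 groups and the single stereocentre C2' carries both N1' and ring A, so C4'–C5' is cut to a C4'=C5' alkene made by ring-closing metathesis of an N1'-allyl arm and a C2'-allyl arm.
3. Ring C is cut at C4–C4a (intramolecular Friedel–Crafts acylation) and at O1–C2 (Mitsunobu inversion of ethyl (R)-3-hydroxy-3-phenylpropanoate on the ring A phenol para to C2').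
4. The metathesis diene comes from allylmagnesium bromide addition to the (S)-tert-butanesulfinyl imine of 2,6-bis(benzyloxy)-4-(triisopropylsilyloxy)benzaldehyde (sets C2' as R), N-allylation and exchange of sulfinyl for Boc; the aldehyde comes from 3,5-bis(benzyloxy)phenol.
5. Order of ring formation: rings A and B are bought, ring D is closed in step 7, ring C in step 12.

Key step: step 7

Assumption: the SMILES is read as 2S at C2 of ring C and 2'R at C2' of ring D, and 3,5-bis(benzyloxy)phenol is taken to be purchasable; benzyl ethers are kept to the end because they survive acid, base and hydride and leave under neutral conditions.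

**Route**

Step 1
Reactants: 1 3,5-bis(benzyloxy)phenol
Product: 3 2,6-bis(benzyloxy)-4-hydroxybenzaldehyde, via aryl iminium chloride 2 (not isolated)
Conditions: POCl3, DMF, 0 °C → rt; then H2O, rt
Reagents that add atoms: N,N-dimethylformamide, CN(C)C=O (formyl carbon; the NMe2 group stays in 2 only); water, O (carbonyl oxygen)
Why: Vilsmeier–Haack formylation, in which the chloroiminium ion attacks the phloroglucinol-type ring preferentially para to the free hydroxyl (between the two benzyloxy groups), as is known for 3,5-dimethoxyphenol; hydrolysis of iminium 2 frees the aldehyde, and the minor hydrogen-bonded ortho-hydroxy isomer is far less polar and should be separable on silica.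

Step 2
Reactants: 3 2,6-bis(benzyloxy)-4-hydroxybenzaldehyde
Product: 4 2,6-bis(benzyloxy)-4-(triisopropylsilyloxy)benzaldehyde
Conditions: i-Pr3SiCl, imidazole, DMF, rt
Reagents that add atoms: triisopropylsilyl chloride, CC(C)[Si](Cl)(C(C)C)C(C)C
Why: Imidazole-promoted O-silylation of the only free phenol, done after the benzyl ethers are in place so that the aryl silyl ether para to the formyl group never meets carbonate or alkoxide bases that would strip it.

Step 3
Reactants: 4 2,6-bis(benzyloxy)-4-(triisopropylsilyloxy)benzaldehyde; 5 (S)-2-methylpropane-2-sulfinamide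
Product: 6 (S,E)-N-[2,6-bis(benzyloxy)-4-(triisopropylsilyloxy)benzylidene]-2-methylpropane-2-sulfinamide
Conditions: Ti(OEt)4, THF, 65 °C
Reagents that add atoms: (S)-2-methylpropane-2-sulfinamide (5), CC(C)(C)[S@](=O)N
Why: Condensation of an aldehyde with tert-butanesulfinamide to the N-sulfinyl aldimine, with Ti(OEt)4 as Lewis acid and water scavenger and heating to offset the hindered, electron-rich carbonyl; only the E imine is expected.

Step 4
Reactants: 6 (S,E)-N-[2,6-bis(benzyloxy)-4-(triisopropylsilyloxy)benzylidene]-2-methylpropane-2-sulfinamide; 7 allylmagnesium bromide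
Product: 8 (S)-N-{(1R)-1-[2,6-bis(benzyloxy)-4-(triisopropylsilyloxy)phenyl]but-3-en-1-yl}-2-methylpropane-2-sulfinamide
Conditions: CH2=CHCH2MgBr (Et2O solution), CH2Cl2, −78 °C; then aq. NH4Cl
Reagents that add atoms: allylmagnesium bromide (7), C=CC[Mg]Br
Why: Diastereoselective 1,2-addition of a Grignard reagent to an N-tert-butanesulfinyl aldimine: in non-coordinating CH2Cl2 magnesium binds the sulfinyl oxygen and delivers allyl through a six-membered chair with tert-butyl equatorial, which for the (S)-sulfinyl imine means attack on the Re face and the R configuration at the new benzylic carbon (the later C2'); the minor diastereomer should be removable on silica.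

Step 5
Reactants: 8 (S)-N-{(1R)-1-[2,6-bis(benzyloxy)-4-(triisopropylsilyloxy)phenyl]but-3-en-1-yl}-2-methylpropane-2-sulfinamide; 9 allyl bromide
Product: 10 (S)-N-allyl-N-{(1R)-1-[2,6-bis(benzyloxy)-4-(triisopropylsilyloxy)phenyl]but-3-en-1-yl}-2-methylpropane-2-sulfinamide
Conditions: LiN(SiMe3)2, DMF/THF, −20 °C → rt
Reagents that add atoms: allyl bromide (9), C=CCBr
Why: SN2 N-alkylation of the lithium sulfinamide by the small, reactive allyl bromide; only the N–H is deprotonated, so the benzylic stereocentre is not touched.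

Step 6
Reactants: 10 (S)-N-allyl-N-{(1R)-1-[2,6-bis(benzyloxy)-4-(triisopropylsilyloxy)phenyl]but-3-en-1-yl}-2-methylpropane-2-sulfinamide
Product: 12 tert-butyl allyl{(1R)-1-[2,6-bis(benzyloxy)-4-(triisopropylsilyloxy)phenyl]but-3-en-1-yl}carbamate, via secondary amine hydrochloride 11 (not isolated)
Conditions: HCl (4 M in dioxane), MeOH, 0 °C; evaporate; then Boc2O, Et3N, THF, 50 °C
Reagents that add atoms: di-tert-butyl dicarbonate, CC(C)(C)OC(=O)OC(=O)OC(C)(C)C; hydrogen chloride, Cl (chloride of 11 only)
Why: Acid methanolysis of the sulfinamide S–N bond (the auxiliary leaves as its methyl sulfinate) frees the secondary amine as hydrochloride 11 at a temperature at which the aryl silyl ether, the benzyl ethers and the benzylic C–N bond should hold, and carbamate formation with Boc2O then masks the nitrogen lone pair so that it cannot bind ruthenium in step 7.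

Step 7
Reactants: 12 tert-butyl allyl{(1R)-1-[2,6-bis(benzyloxy)-4-(triisopropylsilyloxy)phenyl]but-3-en-1-yl}carbamate
Product: 13 tert-butyl (2R)-2-[2,6-bis(benzyloxy)-4-(triisopropylsilyloxy)phenyl]-3,6-dihydro-2H-pyridine-1-carboxylate
Conditions: second-generation Grubbs catalyst RuCl2(=CHPh)(H2IMes)(PCy3) (5 mol %), 1,4-benzoquinone (10 mol %), CH2Cl2 (0.01 M), 40 °C
Reagents that add atoms: none
Why: Ring-closing olefin metathesis: the ruthenium benzylidene should load onto the less hindered N-allyl alkene of 12, the new ruthenium alkylidene then adds across the C-allyl alkene to a ruthenacyclobutane, and cycloreversion expels ethene and forms the C4'=C5' double bond. The closest known reaction type is the metathesis closure of N-acyl N-allyl homoallylamines to 1,2,3,6-tetrahydropyridines. Ring D closes as a six-membered ring with the new alkene inside the ring, where only the Z geometry is possible. No stereocentre is created; C2' was set in step 4 and is not involved, since it is not part of either alkene and carries no hydrogen that the catalyst or the medium can remove. The step needs cyclisation to win over intermolecular metathesis and needs the alkenes not to migrate; high dilution, the gauche arrangement that the branched carbon with its N-Boc and aryl groups imposes on the two allyl arms, and the non-basic carbamate nitrogen secure the first. A short reaction time and 1,4-benzoquinone as scavenger of ruthenium hydride species secure the second.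

Step 8
Reactants: 13 tert-butyl (2R)-2-[2,6-bis(benzyloxy)-4-(triisopropylsilyloxy)phenyl]-3,6-dihydro-2H-pyridine-1-carboxylate
Product: 14 tert-butyl (2R)-2-[2,6-bis(benzyloxy)-4-(triisopropylsilyloxy)phenyl]piperidine-1-carboxylate
Conditions: 4-MeC6H4SO2NHNH2 (excess), NaOAc, DME/H2O, 85 °C
Reagents that add atoms: none
Why: Diimide reduction, in which HN=NH released from the sulfonyl hydrazide transfers two hydrogens to the cis ring alkene in a concerted syn manner and leaves the benzyl ethers, the aryl silyl ether and the carbamate untouched, which a palladium-catalysed hydrogenation would not.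

Step 9
Reactants: 14 tert-butyl (2R)-2-[2,6-bis(benzyloxy)-4-(triisopropylsilyloxy)phenyl]piperidine-1-carboxylate
Product: 16 3,5-bis(benzyloxy)-4-[(2R)-1-methylpiperidin-2-yl]phenol, via N-methylpiperidine silyl ether 15 (not isolated)
Conditions: LiAlH4, THF, 65 °C; H2O/aq. NaOH work-up; then Bu4NF, THF, 0 °C → rt; then H2O
Reagents that add atoms: none
Why: Hydride reduction of a carbamate to an N-methyl amine (the Boc carbonyl carbon becomes the N-CH3 group by way of the hemiaminal aluminate and the iminium ion) followed by fluoride cleavage of the Si–O bond; benzyl ethers survive both reagents, and any silyl ether already lost to hydride converges on the same phenol.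

Step 10
Reactants: 16 3,5-bis(benzyloxy)-4-[(2R)-1-methylpiperidin-2-yl]phenol; 17 ethyl (3R)-3-hydroxy-3-phenylpropanoate
Product: 18 ethyl (3S)-3-{3,5-bis(benzyloxy)-4-[(2R)-1-methylpiperidin-2-yl]phenoxy}-3-phenylpropanoate
Conditions: PPh3, diisopropyl azodicarboxylate (slow addition), THF, 0 °C → rt
Reagents that add atoms: ethyl (3R)-3-hydroxy-3-phenylpropanoate (17), CCOC(=O)C[C@H](c1ccccc1)O
Why: Mitsunobu etherification, in which the unhindered phenol (pKa about 10) protonates the phosphine–azodicarboxylate betaine and the phenoxide displaces the benzylic oxyphosphonium group by SN2 with inversion, turning the (R) alcohol into the (S) aryl ether that becomes C2 of ring C; low temperature and slow addition hold back elimination to the cinnamate.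

Step 11
Reactants: 18 ethyl (3S)-3-{3,5-bis(benzyloxy)-4-[(2R)-1-methylpiperidin-2-yl]phenoxy}-3-phenylpropanoate
Product: 19 (3S)-3-{3,5-bis(benzyloxy)-4-[(2R)-1-methylpiperidin-2-yl]phenoxy}-3-phenylpropanoic acid
Conditions: LiOH, THF/H2O, rt; then 1 M HCl to pH 6
Reagents that add atoms: lithium hydroxide, [Li+].[OH-] (hydroxyl oxygen of the acid)
Why: Ester saponification by acyl–oxygen cleavage at room temperature, where hydrolysis should outpace β-elimination of the phenoxide and the carboxylate formed is no longer prone to it; neither stereocentre bears a hydrogen that hydroxide can remove.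

Step 12
Reactants: 19 (3S)-3-{3,5-bis(benzyloxy)-4-[(2R)-1-methylpiperidin-2-yl]phenoxy}-3-phenylpropanoic acid
Product: 21 (2S)-5,7-bis(benzyloxy)-6-[(2R)-1-methylpiperidin-2-yl]-2-phenyl-2,3-dihydro-4H-chromen-4-one, via mixed trifluoroacetic anhydride 20 (not isolated)
Conditions: (CF3CO)2O, CF3CO2H/CH2Cl2, 0 °C → rt; then aq. NaHCO3
Reagents that add atoms: trifluoroacetic anhydride, O=C(OC(=O)C(F)(F)F)C(F)(F)F (trifluoroacetyl group of 20 only)
Why: Intramolecular Friedel–Crafts acylation through mixed anhydride 20, in which the trialkoxy ring A is nucleophilic enough to be acylated at 0 °C at either of the two equivalent carbons ortho to the ether oxygen, closing the six-membered ring C at C4–C4a, while the amine is protected as its ammonium salt and the C2 ether should not ionise because the neighbouring acyl-bearing CH2 destabilises a benzylic cation.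

Step 13
Reactants: 21 (2S)-5,7-bis(benzyloxy)-6-[(2R)-1-methylpiperidin-2-yl]-2-phenyl-2,3-dihydro-4H-chromen-4-one
Product: 22 (2S)-5,7-dihydroxy-6-[(2R)-1-methylpiperidin-2-yl]-2-phenyl-2,3-dihydro-4H-chromen-4-one
Conditions: H2 (1 atm), Pd/C (10 wt% palladium on carbon), EtOAc/MeOH, rt
Reagents that add atoms: none
Why: Hydrogenolysis of the two aryl benzyl ethers on palladium metal, which should be much faster at 1 atm and room temperature than cleavage of the cyclic benzylic C2–O1 or C2'–N1' bonds; the neutral medium avoids the base-promoted ring opening to the chalcone that would scramble C2.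

**Compound list**

1 | 3,5-bis(benzyloxy)phenol | Oc1cc(OCc2ccccc2)cc(OCc2ccccc2)c1 | starting material
2 | N-[2,6-bis(benzyloxy)-4-hydroxybenzylidene]-N-methylmethanaminium chloride | C[N+](C)=Cc1c(OCc2ccccc2)cc(O)cc1OCc1ccccc1.[Cl-] | intermediate
3 | 2,6-bis(benzyloxy)-4-hydroxybenzaldehyde | O=Cc1c(OCc2ccccc2)cc(O)cc1OCc1ccccc1 | intermediate
4 | 2,6-bis(benzyloxy)-4-(triisopropylsilyloxy)benzaldehyde | O=Cc1c(OCc2ccccc2)cc(O[Si](C(C)C)(C(C)C)C(C)C)cc1OCc1ccccc1 | intermediate
5 | (S)-2-methylpropane-2-sulfinamide | CC(C)(C)[S@](=O)N | starting material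
6 | (S,E)-N-[2,6-bis(benzyloxy)-4-(triisopropylsilyloxy)benzylidene]-2-methylpropane-2-sulfinamide | CC(C)(C)[S@](=O)/N=C/c1c(OCc2ccccc2)cc(O[Si](C(C)C)(C(C)C)C(C)C)cc1OCc1ccccc1 | intermediate
7 | allylmagnesium bromide | C=CC[Mg]Br | starting material
8 | (S)-N-{(1R)-1-[2,6-bis(benzyloxy)-4-(triisopropylsilyloxy)phenyl]but-3-en-1-yl}-2-methylpropane-2-sulfinamide | CC(C)(C)[S@](=O)N[C@H](CC=C)c1c(OCc2ccccc2)cc(O[Si](C(C)C)(C(C)C)C(C)C)cc1OCc1ccccc1 | intermediate
9 | allyl bromide | C=CCBr | starting material
10 | (S)-N-allyl-N-{(1R)-1-[2,6-bis(benzyloxy)-4-(triisopropylsilyloxy)phenyl]but-3-en-1-yl}-2-methylpropane-2-sulfinamide | CC(C)(C)[S@](=O)N(CC=C)[C@H](CC=C)c1c(OCc2ccccc2)cc(O[Si](C(C)C)(C(C)C)C(C)C)cc1OCc1ccccc1 | intermediate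
11 | (1R)-N-allyl-1-[2,6-bis(benzyloxy)-4-(triisopropylsilyloxy)phenyl]but-3-en-1-amine hydrochloride | C=CCN[C@H](CC=C)c1c(OCc2ccccc2)cc(O[Si](C(C)C)(C(C)C)C(C)C)cc1OCc1ccccc1.Cl | intermediate
12 | tert-butyl allyl{(1R)-1-[2,6-bis(benzyloxy)-4-(triisopropylsilyloxy)phenyl]but-3-en-1-yl}carbamate | C=CCN(C(=O)OC(C)(C)C)[C@H](CC=C)c1c(OCc2ccccc2)cc(O[Si](C(C)C)(C(C)C)C(C)C)cc1OCc1ccccc1 | intermediate
13 | tert-butyl (2R)-2-[2,6-bis(benzyloxy)-4-(triisopropylsilyloxy)phenyl]-3,6-dihydro-2H-pyridine-1-carboxylate | CC(C)(C)OC(=O)N1CC=CC[C@@H]1c1c(OCc2ccccc2)cc(O[Si](C(C)C)(C(C)C)C(C)C)cc1OCc1ccccc1 | intermediate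
14 | tert-butyl (2R)-2-[2,6-bis(benzyloxy)-4-(triisopropylsilyloxy)phenyl]piperidine-1-carboxylate | CC(C)(C)OC(=O)N1CCCC[C@@H]1c1c(OCc2ccccc2)cc(O[Si](C(C)C)(C(C)C)C(C)C)cc1OCc1ccccc1 | intermediate
15 | (2R)-2-[2,6-bis(benzyloxy)-4-(triisopropylsilyloxy)phenyl]-1-methylpiperidine | CN1CCCC[C@@H]1c1c(OCc2ccccc2)cc(O[Si](C(C)C)(C(C)C)C(C)C)cc1OCc1ccccc1 | intermediate
16 | 3,5-bis(benzyloxy)-4-[(2R)-1-methylpiperidin-2-yl]phenol | CN1CCCC[C@@H]1c1c(OCc2ccccc2)cc(O)cc1OCc1ccccc1 | intermediate
17 | ethyl (3R)-3-hydroxy-3-phenylpropanoate | CCOC(=O)C[C@H](c1ccccc1)O | starting material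
18 | ethyl (3S)-3-{3,5-bis(benzyloxy)-4-[(2R)-1-methylpiperidin-2-yl]phenoxy}-3-phenylpropanoate | CN1CCCC[C@@H]1c1c(OCc2ccccc2)cc(O[C@@H](CC(=O)OCC)c2ccccc2)cc1OCc1ccccc1 | intermediate
19 | (3S)-3-{3,5-bis(benzyloxy)-4-[(2R)-1-methylpiperidin-2-yl]phenoxy}-3-phenylpropanoic acid | CN1CCCC[C@@H]1c1c(OCc2ccccc2)cc(O[C@@H](CC(=O)O)c2ccccc2)cc1OCc1ccccc1 | intermediate
20 | (3S)-3-{3,5-bis(benzyloxy)-4-[(2R)-1-methylpiperidin-2-yl]phenoxy}-3-phenylpropanoic trifluoroacetic anhydride (present as its trifluoroacetate salt) | CN1CCCC[C@@H]1c1c(OCc2ccccc2)cc(O[C@@H](CC(=O)OC(=O)C(F)(F)F)c2ccccc2)cc1OCc1ccccc1 | intermediate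
21 | (2S)-5,7-bis(benzyloxy)-6-[(2R)-1-methylpiperidin-2-yl]-2-phenyl-2,3-dihydro-4H-chromen-4-one | CN1CCCC[C@@H]1c1c(OCc2ccccc2)cc2c(c1OCc1ccccc1)C(=O)C[C@@H](c1ccccc1)O2 | intermediate
22 | (2S)-5,7-dihydroxy-6-[(2R)-1-methylpiperidin-2-yl]-2-phenyl-2,3-dihydro-4H-chromen-4-one | CN1CCCC[C@@H]1c1c(O)cc2c(c1O)C(=O)C[C@@H](c1ccccc1)O2 | target

**Step count**

Total steps: 13. Longest linear sequence: 13 steps (1 → 22).

**Steps most likely to fail**

Step 10. The activated benzylic oxyphosphonium ion may lose its acidic α-hydrogen (elimination to the cinnamate) or ionise before the phenoxide arrives, so that etherification is outrun or inversion is incomplete. The fallback makes the ether from an alcohol that has no acidifying carbonyl group and unveils the acid afterwards. Setting out from 16, Mitsunobu coupling (PPh3, diisopropyl azodicarboxylate, toluene, 0 °C) with commercial (R)-1-phenylbut-3-en-1-ol should give, with inversion, (2R)-2-{2,6-bis(benzyloxy)-4-[(1S)-1-phenylbut-3-en-1-yloxy]phenyl}-1-methylpiperidine F1. Oxidative cleavage of the terminal alkene (OsO4 cat., NaIO4, 2,6-lutidine, dioxane/H2O) should give (3S)-3-{3,5-bis(benzyloxy)-4-[(2R)-1-methylpiperidin-2-yl]phenoxy}-3-phenylpropanal F2. Buffered chlorite oxidation (NaClO2, NaH2PO4, 2-methyl-2-butene, t-BuOH/H2O) should then come back to the route at acid 19, replacing steps 10 and 11.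

Step 12. Under the acidic acylation conditions the benzylic C2–O bond may be cleaved, or a benzyl group may migrate from oxygen to carbon, before ring C closes. The fallback closes ring C through an aryl anion in place of an acylium-type electrophile. Setting out from 19, amide coupling (MeNH(OMe)·HCl, EDC·HCl, HOBt, i-Pr2NEt, CH2Cl2) should give (3S)-3-{3,5-bis(benzyloxy)-4-[(2R)-1-methylpiperidin-2-yl]phenoxy}-N-methoxy-N-methyl-3-phenylpropanamide F3. Bromination of ring A with N-bromosuccinimide (amine first protonated with 1 equiv CF3CO2H, MeCN, −20 °C) should place one bromine ortho to the ether oxygen and give (3S)-3-{3,5-bis(benzyloxy)-2-bromo-4-[(2R)-1-methylpiperidin-2-yl]phenoxy}-N-methoxy-N-methyl-3-phenylpropanamide F4. Bromine–lithium exchange with tert-butyllithium (THF, −78 °C) and attack of the aryllithium on the amide (Parham-type cyclisation) should come back to the route at 21.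

Step 7. Turnover on the crowded diene may be slow, so that ruthenium hydride species shift the alkenes toward nitrogen or intermolecular metathesis takes over. The fallback closes ring D at N1'–C6' by reduction of a cyclic imine instead of by metathesis. Setting out from sulfinyl imine F9 (from 4 and the appropriate enantiomer of tert-butanesulfinamide, Ti(OEt)4, THF), [3-(1,3-dioxolan-2-yl)propyl]magnesium bromide F5 (from 2-(3-bromopropyl)-1,3-dioxolane and Mg turnings, THF) should add in CH2Cl2 at −78 °C to give N-{(1R)-1-[2,6-bis(benzyloxy)-4-(triisopropylsilyloxy)phenyl]-4-(1,3-dioxolan-2-yl)butyl}-2-methylpropane-2-sulfinamide F6. CF3CO2H/H2O should remove the sulfinyl group and the acetal and close (2R)-2-[2,6-bis(benzyloxy)-4-(triisopropylsilyloxy)phenyl]-2,3,4,5-tetrahydropyridine F7, which Et3SiH added to the same flask should reduce to (2R)-2-[2,6-bis(benzyloxy)-4-(triisopropylsilyloxy)phenyl]piperidine F8. Reductive methylation (aqueous CH2O, NaBH(OAc)3, 1,2-dichloroethane) should come back to the route at 15, which is desilylated as in the second half of step 9.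

**Further compounds**

F1 | step 10 | (2R)-2-{2,6-bis(benzyloxy)-4-[(1S)-1-phenylbut-3-en-1-yloxy]phenyl}-1-methylpiperidine | CN1CCCC[C@@H]1c1c(OCc2ccccc2)cc(O[C@@H](CC=C)c2ccccc2)cc1OCc1ccccc1
F2 | step 10 | (3S)-3-{3,5-bis(benzyloxy)-4-[(2R)-1-methylpiperidin-2-yl]phenoxy}-3-phenylpropanal | CN1CCCC[C@@H]1c1c(OCc2ccccc2)cc(O[C@@H](CC=O)c2ccccc2)cc1OCc1ccccc1
F3 | step 12 | (3S)-3-{3,5-bis(benzyloxy)-4-[(2R)-1-methylpiperidin-2-yl]phenoxy}-N-methoxy-N-methyl-3-phenylpropanamide | CN1CCCC[C@@H]1c1c(OCc2ccccc2)cc(O[C@@H](CC(=O)N(C)OC)c2ccccc2)cc1OCc1ccccc1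
F4 | step 12 | (3S)-3-{3,5-bis(benzyloxy)-2-bromo-4-[(2R)-1-methylpiperidin-2-yl]phenoxy}-N-methoxy-N-methyl-3-phenylpropanamide | CN1CCCC[C@@H]1c1c(OCc2ccccc2)cc(O[C@@H](CC(=O)N(C)OC)c2ccccc2)c(Br)c1OCc1ccccc1
F5 | step 7 | [3-(1,3-dioxolan-2-yl)propyl]magnesium bromide | Br[Mg]CCCC1OCCO1
F6 | step 7 | N-{(1R)-1-[2,6-bis(benzyloxy)-4-(triisopropylsilyloxy)phenyl]-4-(1,3-dioxolan-2-yl)butyl}-2-methylpropane-2-sulfinamide | CC(C)(C)S(=O)N[C@H](CCCC1OCCO1)c1c(OCc2ccccc2)cc(O[Si](C(C)C)(C(C)C)C(C)C)cc1OCc1ccccc1
F7 | step 7 | (2R)-2-[2,6-bis(benzyloxy)-4-(triisopropylsilyloxy)phenyl]-2,3,4,5-tetrahydropyridine | N1=CCCC[C@@H]1c1c(OCc2ccccc2)cc(O[Si](C(C)C)(C(C)C)C(C)C)cc1OCc1ccccc1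
F8 | step 7 | (2R)-2-[2,6-bis(benzyloxy)-4-(triisopropylsilyloxy)phenyl]piperidine | N1CCCC[C@@H]1c1c(OCc2ccccc2)cc(O[Si](C(C)C)(C(C)C)C(C)C)cc1OCc1ccccc1
F9 | step 7 | (E)-N-[2,6-bis(benzyloxy)-4-(triisopropylsilyloxy)benzylidene]-2-methylpropane-2-sulfinamide (a single enantiomer; the sulfur is written without its configuration here and in F6) | CC(C)(C)S(=O)/N=C/c1c(OCc2ccccc2)cc(O[Si](C(C)C)(C(C)C)C(C)C)cc1OCc1ccccc1
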